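The constants used here are those of an exercise; no experiment stands behind them.

Slowness is the thing to watch here: the constant 0.00931 L mol⁻¹ min⁻¹ of the step from bis adduct to triple product is smaller than those of the other steps between two species.

| flask | substrate | partner | time |
|---|---|---|---|
| south | 0.50 M | 1.30 equiv | 8.0 h |
| east | 0.50 M | 2.00 equiv | 8.0 h |
| north-east | 0.50 M | 2.90 equiv | 8.0 h |

    first product → side product B (k1 = 0.00746 min⁻¹)
    partner + first product → bis adduct + by-product (k2 = 0.126 L mol⁻¹ min⁻¹)
    substrate + partner → first product + by-product (k3 = 0.0432 L mol⁻¹ min⁻¹)
    partner + bis adduct → triple product + by-product (k4 = 0.00931 L mol⁻¹ min⁻¹)
    substrate + by-product → side product A (k5 = 0.0365 L mol⁻¹ min⁻¹)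

- which of these there is most of at the end, counted by the substrate in it, south (side product A / bis adduct / side product B / triple product)
- which of these there is most of at the end, counted by the substrate in it, east (side product A / bis adduct / side product B / triple product)
- which of these there is most of at the end, counted by the substrate in it, north-east (side product A / bis adduct / side product B / triple product)
- amount of the one of these that there is most of at the end, in percent of the substrate charged, south
- amount of the one of these that there is most of at the end, in percent of the substrate charged, east
- amount of the one of these that there is most of at the end, in percent of the substrate charged, north-east

You can draw the curve of bis adduct by hand for east; I reckon that flask and leave the other two alone. At the start, [substrate] falls with a first-order constant 0.0432 L mol⁻¹ min⁻¹ times [partner], which is 2.59 h⁻¹, a half-life of 0.267 h. First product starts at nil, so the curve of bis adduct starts with zero slope. The step from first product to bis adduct has the larger constant, 0.126 L mol⁻¹ min⁻¹ against 0.0432 L mol⁻¹ min⁻¹ for the step making first product, and I take that as enough to draw first product as a small intermediate once it has built up. Side product A starts with zero slope too: it needs by-product, and none is charged. Once [by-product] equals [partner], its step takes 45.8% of the substrate used.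

Between nil and that share I guess the knee of bis adduct at 66.7% of the substrate charged, with a third lost to the side products. Each bis adduct holds two partners, so, leaving aside the one partner in each side product B, 0.667 of partner remains per substrate charged, matching the bis adduct share. From the knee on, the two fall together as a second-order pair at equal concentrations.

So define the tail rate, 0.279 h⁻¹, the constant of that step times the charged substrate concentration: the reciprocal of the bis adduct share rises by this amount each hour. Bis adduct and triple product then cross after 5.37 h, far later than the substrate half-life. At 8.0 h bis adduct stands at 26.8% and triple product at 39.9%, above the side-product third, on a curve flattening towards 66.7%. I commit to triple product for east.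

The forecast names side product A at 40% for south, triple product at 37% for east and triple product at 63% for north-east, and says of east that “slow bis adduct to triple conversion dominates”. Its east figure is lower than my 39.9%.

The simulation gives side product A at 39.7% in south, triple product at 37.9% in east and triple product at 63.6% in north-east. In east, the step making bis adduct had 99.9% of its turnover behind it after 4.00 h, while the step making triple product had 17% behind it after 0.800 h. Starting from the 36.8% of bis adduct at 4.00 h, the tail rate gives 26.1% at the end of east, against 25.3% in the flask. The east recipe read at 3.0 h still holds most bis adduct, and the tail rate gives 42.8% there, against 41.2% in that flask.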